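**Retrosynthetic overview**
- The target is 5,6,8,2′,5′-pentamethoxyflavone; the last operation is double O-methylation of the 5,8-dihydroxy-6-methoxyflavone.
- The strategy rests on the A ring (C4a–C5–C6–C7–C8–C8a): para oxygens at C5 and C8, OMe at C6 and H at C7. This is the hydroquinone pattern produced when a 4-hydroxy-3-methoxycyclobutenone attached to C5 of a 2-aryl-4-pyranone ring-expands, forming the C8–C8a bond.
- The cyclobutenone carbinol comes from a C5-magnesiated 2-aryl-4-pyranone and 3-methoxycyclobutene-1,2-dione, itself made from dimethyl squarate.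
- The pyranone (C ring) comes from a hetero-Diels–Alder reaction of 2,5-dimethoxybenzaldehyde with Danishefsky's diene, iodination at C5 of the dihydropyranone (the only vinylic α-position, so no regiochemical question), then dehydrogenation.
- Ring order: B ring purchased, C ring in step 1, A ring last in step 6.

Key step: step 6

Remark: the target has no stereocentre and is achiral, so no enantiocontrol is needed. The stereocentres of intermediates 3, 4, 5, 8, 11 and 13 are formed racemic and are all removed before the target.

**Route**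

Step 1
Reactants: 1 2,5-dimethoxybenzaldehyde; 2 Danishefsky's diene, (E)-1-methoxy-3-(trimethylsilyloxy)buta-1,3-diene
Product: 4 2-(2,5-dimethoxyphenyl)-2,3-dihydro-4H-pyran-4-one (racemic), via silyloxy dihydropyran cycloadduct 3 (not isolated)
Conditions: ZnCl2, THF, rt; then TFA (cat.), CH2Cl2, 0 °C, aqueous work-up
Reagents that add atoms: none
Why: Lewis-acid-promoted hetero-Diels–Alder reaction of an aromatic aldehyde with the siloxy diene, followed by acid unmasking of the silyl enol ether and β-elimination of methanol, should give the dihydropyranone; C2 is formed racemic and is removed in step 3.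

Step 2
Reactants: 4 2-(2,5-dimethoxyphenyl)-2,3-dihydro-4H-pyran-4-one
Product: 5 2-(2,5-dimethoxyphenyl)-5-iodo-2,3-dihydro-4H-pyran-4-one (racemic)
Conditions: I2, pyridine, CH2Cl2, 0 °C to rt
Reagents that add atoms: iodine, II
Why: Johnson-type α-iodination of a cyclic vinylogous ester should place iodine at C5, the only vinylic α-carbon, and iodine/pyridine is too weak an electrophile to attack the dimethoxyarene.

Step 3
Reactants: 5 2-(2,5-dimethoxyphenyl)-5-iodo-2,3-dihydro-4H-pyran-4-one
Product: 6 2-(2,5-dimethoxyphenyl)-5-iodo-4H-pyran-4-one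
Conditions: DDQ, 1,4-dioxane, reflux
Reagents that add atoms: none
Why: DDQ dehydrogenation of the flavanone-to-flavone type should work because hydride abstraction from the benzylic, oxygen-bearing C2–H gives an oxocarbenium ion stabilised by the electron-rich aryl group, and loss of a C3 proton then gives the 4-pyranone while the vinyl iodide is untouched.

Step 4
Reactants: 7 dimethyl squarate (3,4-dimethoxycyclobut-3-ene-1,2-dione)
Product: 9 3-methoxycyclobut-3-ene-1,2-dione, via 4-hydroxy-2,3-dimethoxycyclobutenone 8 (not isolated)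
Conditions: LiAlH(OtBu)3, THF, −78 to −20 °C, cold 1 M HCl quench; crude 8 then TFAA, CH2Cl2, −78 to 0 °C
Reagents that add atoms: none
Why: The hindered hydride should stop at 1,2-mono-reduction of one squarate carbonyl; trifluoroacetylation and ionisation of the carbinol then give a methoxy-stabilised cyclobutenyl cation that loses its methyl group to trifluoroacetate, the known 1,3-carbonyl transposition of 4-hydroxy-2,3-dialkoxycyclobutenones, run without water to spare the labile methyl semisquarate.

Step 5
Reactants: 6 2-(2,5-dimethoxyphenyl)-5-iodo-4H-pyran-4-one; 9 3-methoxycyclobut-3-ene-1,2-dione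
Product: 11 racemic 2-(2,5-dimethoxyphenyl)-5-(1-hydroxy-2-methoxy-4-oxocyclobut-2-en-1-yl)-4H-pyran-4-one, via pyranonylmagnesium chloride 10 (not isolated)
Conditions: iPrMgCl·LiCl (1.0 equiv), THF, −40 °C; cannulated into 9, THF, −78 °C; sat. aq. NH4Cl
Reagents that add atoms: none
Why: Iodine–magnesium exchange at the sp2 C–I bond of the α-iodo-β-alkoxy enone (no enolisable protons in the 4-pyranone) should give a Grignard reagent that adds 1,2 to the ketone-like C2 carbonyl of 9 and not to the C1 carbonyl, which is deactivated as a vinylogous ester, so the carbinol carbon ends up next to the methoxy-bearing carbon; the new quaternary stereocentre is racemic and is destroyed in step 6.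

Step 6
Reactants: 11 racemic 2-(2,5-dimethoxyphenyl)-5-(1-hydroxy-2-methoxy-4-oxocyclobut-2-en-1-yl)-4H-pyran-4-one
Product: 14 2-(2,5-dimethoxyphenyl)-5,8-dihydroxy-6-methoxy-4H-chromen-4-one, via vinylketene 12 (not isolated), via 8aH-chromene-4,8-dione tautomer 13 (not isolated)
Conditions: degassed p-xylene, reflux (138 °C), Ar
Reagents that add atoms: none
Why: Heating should open the cyclobutenone by conrotatory 4π cleavage of its C1–C4 bond to the (Z)-vinylketene 12, whose ketene carbon then bonds to pyranone C6 (the CH next to the ring oxygen) in a 6π electrocyclisation to dienone 13, and the C8a hydrogen of 13 shifts to oxygen to aromatise the new ring. The closest known reaction is the Moore ring expansion of 4-aryl- and 4-alkenyl-4-hydroxycyclobutenones to hydroquinones, applied here with a 4-pyranon-3-yl group as the unsaturated substituent. The one ring closed is the six-membered carbocyclic A ring, by thermal disrotatory 6π closure that makes the C8–C8a bond. The only new stereocentre, C8a of 13, is transient and vanishes on tautomerisation, so nothing needs to be controlled. The step needs the pyranone to rotate inward on ring opening, which the donor hydroxyl secures by rotating outward (torquoselectivity), and closure can only occur at C6 because the other neighbour of the attachment carbon is the C4 carbonyl carbon. The connectivity of 11 fixes the oxygen pattern (carbinol carbon to C5, C–OMe to C6, CH to C7, ketene carbon to C8), and air is excluded because the hydroquinone would otherwise oxidise to the 5,8-quinone.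

Step 7
Reactants: 14 2-(2,5-dimethoxyphenyl)-5,8-dihydroxy-6-methoxy-4H-chromen-4-one
Product: 15 2-(2,5-dimethoxyphenyl)-5,6,8-trimethoxy-4H-chromen-4-one (target)
Conditions: Me2SO4 (excess), K2CO3, acetone, reflux, Ar
Reagents that add atoms: dimethyl sulfate, COS(=O)(=O)OC
Why: Williamson O-methylation should convert both phenols, the chelated 5-OH needing the excess reagent and prolonged reflux that are standard for 5-hydroxyflavones, while argon keeps the hydroquinone dianion from oxidising.

**Compound list**
1 | 2,5-dimethoxybenzaldehyde | COc1ccc(OC)c(C=O)c1 | starting material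
2 | Danishefsky's diene, (E)-1-methoxy-3-(trimethylsilyloxy)buta-1,3-diene | CO/C=C/C(=C)O[Si](C)(C)C | starting material
3 | {[2-(2,5-dimethoxyphenyl)-6-methoxy-3,6-dihydro-2H-pyran-4-yl]oxy}trimethylsilane (racemic, cis/trans mixture) | COC1C=C(O[Si](C)(C)C)CC(c2cc(OC)ccc2OC)O1 | intermediate
4 | 2-(2,5-dimethoxyphenyl)-2,3-dihydro-4H-pyran-4-one (racemic) | COc1ccc(OC)c(C2CC(=O)C=CO2)c1 | intermediate
5 | 2-(2,5-dimethoxyphenyl)-5-iodo-2,3-dihydro-4H-pyran-4-one (racemic) | COc1ccc(OC)c(C2CC(=O)C(I)=CO2)c1 | intermediate
6 | 2-(2,5-dimethoxyphenyl)-5-iodo-4H-pyran-4-one | COc1ccc(OC)c(-c2cc(=O)c(I)co2)c1 | intermediate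
7 | dimethyl squarate (3,4-dimethoxycyclobut-3-ene-1,2-dione) | COC1=C(OC)C(=O)C1=O | starting material
8 | 4-hydroxy-2,3-dimethoxycyclobut-2-en-1-one (racemic) | COC1=C(OC)C(=O)C1O | intermediate
9 | 3-methoxycyclobut-3-ene-1,2-dione | COC1=CC(=O)C1=O | intermediate
10 | chloro[6-(2,5-dimethoxyphenyl)-4-oxo-4H-pyran-3-yl]magnesium | COc1ccc(OC)c(-c2cc(=O)c([Mg]Cl)co2)c1 | intermediate
11 | 2-(2,5-dimethoxyphenyl)-5-(1-hydroxy-2-methoxy-4-oxocyclobut-2-en-1-yl)-4H-pyran-4-one (racemic) | COC1=CC(=O)C1(O)c1coc(-c2cc(OC)ccc2OC)cc1=O | intermediate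
12 | (Z)-vinylketene, 2-(2,5-dimethoxyphenyl)-5-(1-hydroxy-2-methoxy-4-oxobuta-1,3-dien-1-yl)-4H-pyran-4-one | O=C=C/C(OC)=C(/O)c1coc(-c2cc(OC)ccc2OC)cc1=O | intermediate
13 | 2-(2,5-dimethoxyphenyl)-5-hydroxy-6-methoxy-8aH-chromene-4,8-dione (racemic) | COC1=CC(=O)C2OC(=CC(=O)C2=C1O)c1cc(OC)ccc1OC | intermediate
14 | 2-(2,5-dimethoxyphenyl)-5,8-dihydroxy-6-methoxy-4H-chromen-4-one | COc1ccc(OC)c(-c2cc(=O)c3c(O)c(OC)cc(O)c3o2)c1 | intermediate
15 | 2-(2,5-dimethoxyphenyl)-5,6,8-trimethoxy-4H-chromen-4-one | COc1ccc(OC)c(-c2cc(=O)c3c(OC)c(OC)cc(OC)c3o2)c1 | target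

**Step count**
Total steps: 7. Longest linear sequence: 6 steps (steps 1, 2, 3, 5, 6, 7); step 4 is the convergent branch.

**Steps most likely to fail**

1. Step 6 (key step). The vinylketene may fail to close onto the electron-poor pyranone C6 and instead be trapped by its own enol hydroxyl (inward rotation, leading to a butenolide) or oligomerise. The hydroquinone may also oxidise in air during isolation. The fallback abandons the cyclobutenone and builds the flavone by the chalcone route; it sets out from 1 and comes back at 15.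
   - 1,2,4,5-Tetramethoxybenzene is ortho-lithiated (n-BuLi, THF) and acylated with N-methoxy-N-methylacetamide to give 1-(2,3,5,6-tetramethoxyphenyl)ethanone F1.
   - BCl3 (CH2Cl2, −78 to 0 °C) removes one methyl ortho to the carbonyl by chelation to give 1-(2-hydroxy-3,5,6-trimethoxyphenyl)ethanone F2.
   - Claisen–Schmidt condensation of F2 with aldehyde 1 (KOH, EtOH) gives (E)-3-(2,5-dimethoxyphenyl)-1-(2-hydroxy-3,5,6-trimethoxyphenyl)prop-2-en-1-one F3.
   - Oxidative cyclisation of F3 (cat. I2, DMSO, 130 °C) should give 15 directly.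

2. Step 5. The magnesiated pyranone may fragment by ring opening, add to C6 of a second pyranone, or attack the semisquarate at its methoxy-bearing carbon (addition–elimination) in place of the C2 carbonyl. The fallback masks the pyranone carbonyl so that an ordinary vinyllithium can be used; it sets out from 6 and comes back at 11.
   - Thioketalisation of 6 (propane-1,3-dithiol, BF3·OEt2, CH2Cl2) gives 8-(2,5-dimethoxyphenyl)-11-iodo-9-oxa-1,5-dithiaspiro[5.5]undeca-7,10-diene F4.
   - Iodine–lithium exchange (n-BuLi, THF, −78 °C) and addition to 9 give the dithiane-protected carbinol, 4-[8-(2,5-dimethoxyphenyl)-9-oxa-1,5-dithiaspiro[5.5]undeca-7,10-dien-11-yl]-4-hydroxy-3-methoxycyclobut-2-en-1-one F5.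
   - Alkylative dethioketalisation of F5 (MeI, CaCO3, aqueous MeCN) should release 11.

3. Step 3. Dehydrogenation may stall, or DDQ may degrade the electron-rich dimethoxyarene by electron transfer. The fallback introduces the double bond by selenoxide elimination; it sets out from 5 and comes back at 6.
   - α′-Deprotonation of 5 (LiHMDS, THF, −78 °C) and trapping with PhSeCl give 2-(2,5-dimethoxyphenyl)-5-iodo-3-(phenylselanyl)-2,3-dihydro-4H-pyran-4-one F6, expected mainly as the trans isomer.
   - Oxidation (H2O2, pyridine, CH2Cl2, 0 °C) and syn-elimination of the selenoxide across C2–C3 should give 6.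

**Further compounds**
F1 | step 6 | 1-(2,3,5,6-tetramethoxyphenyl)ethanone | CC(=O)c1c(OC)c(OC)cc(OC)c1OC
F2 | step 6 | 1-(2-hydroxy-3,5,6-trimethoxyphenyl)ethanone | CC(=O)c1c(O)c(OC)cc(OC)c1OC
F3 | step 6 | (E)-3-(2,5-dimethoxyphenyl)-1-(2-hydroxy-3,5,6-trimethoxyphenyl)prop-2-en-1-one | COc1ccc(OC)c(/C=C/C(=O)c2c(O)c(OC)cc(OC)c2OC)c1
F4 | step 5 | 8-(2,5-dimethoxyphenyl)-11-iodo-9-oxa-1,5-dithiaspiro[5.5]undeca-7,10-diene | COc1ccc(OC)c(C2=CC3(SCCCS3)C(I)=CO2)c1
F5 | step 5 | 4-[8-(2,5-dimethoxyphenyl)-9-oxa-1,5-dithiaspiro[5.5]undeca-7,10-dien-11-yl]-4-hydroxy-3-methoxycyclobut-2-en-1-one (racemic) | COC1=CC(=O)C1(O)C1=COC(c2cc(OC)ccc2OC)=CC13SCCCS3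
F6 | step 3 | 2-(2,5-dimethoxyphenyl)-5-iodo-3-(phenylselanyl)-2,3-dihydro-4H-pyran-4-one (racemic, mixture of diastereomers) | COc1ccc(OC)c(C2OC=C(I)C(=O)C2[Se]c2ccccc2)c1
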